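## The problem

1. The target is a C32 polypropionate with two fully substituted 4-pyranones on one chain, numbered here C1–C23: the ethyl end of ring A (C1–C2), ring A (C3–C7 plus ring oxygen), the acyclic stretch C8–C14, ring B (C15–C19 plus ring oxygen) and the side chain C20–C23.
2. The chain carries an E-trisubstituted alkene (C9=C10) and seven stereocentres in three groups: C8 (S) alone between ring A and the alkene; the tetrad C11(OH, S)–C12(CH3, S)–C13(OH, S)–C14(CH3, S) with an anti,syn,anti pattern; and the anti pair C20(CH3, R)–C21(OH, R) beyond ring B.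
3. Inside the tetrad the C11 hydroxyl is 1,3 to C13 and can direct it, and C14 relates to C13 as a Felkin (anti) partner, whereas the C13/C14 pair (S,S) and the C20/C21 pair (R,R) are mirror images across ring B and C8 is insulated by the alkene, so each group needs its own source of absolute configuration.
4. The fragile points are the ring-attached methines C8, C14 and C20, whose C–H bonds are vinylogously acidic (C8 is also allylic); the β-hydroxyls at C13 and C21 can be lost by elimination or retro-aldol once the neighbouring methine is deprotonated, and the allylic C11 hydroxyl ionises in strong acid.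
5. The usual answer builds each pyranone late from an acyclic 1,3,5-triketone, which makes the route long and linear.
6. Two features suggest otherwise: rings A and B are the same heterocycle, 2,6-diethyl-3,5-dimethyl-4-pyranone (3), with C8, C14 and C20 as its lateral CH2 carbons.
7. In addition, C14 is both the lateral carbon on C15 of ring B and the α-carbon of C13, so at the C13-ketone level C14–H is doubly activated and stereolabile while the C11 hydroxyl sits 1,3 to that ketone.
8. That pairing makes the key step possible: a hydroxyl-directed reduction of the C13 ketone in which C11 fixes C13 and the equilibrating C14 is selected by the ketone face that C11 opens.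

## Retrosynthesis

**C8–C9 (21 ⇒ 20 + 16).** The single bond between the ring A lateral carbon and the alkene is cut.
- Against its neighbours: cutting C10–C11 would need an alkenyl-metal addition to a C11 aldehyde against the Felkin preference of C12, with C8 carried through all later steps. Cutting C9=C10 by olefination would need a C8 aldehyde flanked by ring A, which cannot hold its configuration.
- Gain: C8, the most fragile centre, is made last, from racemic 16 (one step from 3), without base. Precursor 20 lacks ring A and C8.
- Asked of the forward step: an enantioconvergent nickel-catalysed cross-electrophile coupling that keeps the E geometry and tolerates three free hydroxyls.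

**C13–H and the configuration of C14 (20 ⇒ 19, key step).** No skeletal bond is cut; C13 returns to a ketone and C14 to an epimer mixture.
- Against its neighbours: setting C14 while the C13–C14 bond forms (aldehyde-level aldol) offers no control element for C14. A reagent-controlled reduction would have to override C12.
- Gain: 19 has two fewer defined stereocentres and comes in one step from two small fragments.
- Asked of the forward step: hydride delivered from the C11 oxygen to one face of C13, C14 epimerising faster than it is reduced, and the epimer that leads to 20 reacting faster.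

**C13–C14 (19 ⇒ 7 + 15).** The bond is cut at the acyl level, between the lateral carbanion of the remaining ethyl group of 7 and the N-methoxy-N-methylamide 15.
- Against its neighbours: C12–C13 or C11–C12 cuts put an enolisable ketone next to ring B and lose the auxiliary as the source of absolute configuration.
- Gain: ring B with its finished C20/C21 pair (7) and a seven-carbon acyl piece (15).
- Asked of the forward step: lateral deprotonation at the C14 CH2 rather than the C20 CH next to the alkoxide, and a stable tetrahedral adduct so the more acidic product cannot quench the carbanion.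

**C21–H and C20–C21 (7 ⇒ 6 ⇒ 3 + 4).** The C21 carbinol goes back to ketone 6, whose C20 is flanked by the ketone and C19 of ring B and so racemises. A ketoreductase can then convert all of 6 into one anti isomer. The C20–C21 bond comes from lateral acylation of 3 with amide 4. No small reagent distinguishes ethyl from the branched substituent at this dialkyl ketone with enantiocontrol, which speaks for the enzyme.

**C11–C12 (15 ⇒ 14 ⇒ 11 + 12; 11 ⇒ 10 ⇒ 8).** The anti C11/C12 pair is cut as an auxiliary-controlled anti-aldol between propanoyl oxazolidinone 12 and the non-enolisable bromo-enal 11. The E-alkene and the C10 methyl come from methylalumination of prop-2-yn-1-ol (8). The bromide on C9 is the handle for the last step and is inert to everything in between.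

**Ring A partner and the pyranone (16 ⇒ 3; 3 ⇒ 1 + 2).** Chloride 16 is 3 chlorinated at one lateral carbon by radical substitution, so no carbanion meets the product. Pyranone 3 is the double acylation–cyclodehydration product of 3-pentanone (1) and propanoic anhydride (2). One achiral pyranone serves three times.

## Roads not taken

**Alternative 1: both pyranones from acyclic triketones (the obvious plan).**
- Cut: the ring C–O bonds of both rings, leading back to 1,3,5-triketones such as A1 for ring B, assembled by iterative aldol and oxidation on 3-pentanone units.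
- Forward key step: acid-promoted cyclodehydration of each triketone (closure at oxygen).
- Why the chosen plan is better: each ring costs several operations (two C–C bond formations, oxidations, cyclisation) against one for 3. The triketones are tautomer and epimer mixtures. C14, C20 and especially C8 (α to a ketone and allylic) sit next to carbonyl groups through many steps. The sequence is linear.

**Alternative 2: C13–C14 by lateral aldol of two finished pyranones.**
- Cut: C13–C14 at the aldehyde level, lateral carbanion 17 plus the ring A aldehyde A2.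
- Forward key step: vinylogous aldol addition.
- Why the chosen plan is better: the metal sits on the remote ring carbonyl oxygen, so the transition state is open and C14 is uncontrolled; only C13 follows Felkin. The basic carbanion also meets the C8–H of A2, the most acidic C–H in either partner, and protecting groups are needed. The chosen plan forms the same bond at the acyl level, sets C14 afterwards, and adds ring A last.

**Alternative 3: C11–C12 by aldol of a ring B ethyl ketone with a ring A enal.**
- Cut: C11–C12, ethyl ketone A3 plus enal A4.
- Forward key step: anti-selective boron aldol followed by 1,3-anti reduction, or a tandem aldol–Tishchenko reaction.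
- Why the chosen plan is better: enolisation of A3 goes to the doubly activated C14, not to C12. Neither partner has a stereocentre close enough to set the absolute configuration of the new centres. The C8–H of A4 is γ to the aldehyde and lateral to ring A, so it dienolises under amine and Lewis acid.

Key step: step 10

Assumption: the SMILES is read as (8S,9E,11S,12S,13S,14S,20R,21R) in the chain numbering given above.

Assumption: in step 6 the (S)-benzyl auxiliary shields the same enolate face as in its chelate-controlled alkylations, which gives the (2R,3S) adduct 14.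

Remark: C12 is R in 14, 15 and 19 and S in 20 and 21 only because the CIP rank of C13 changes; no bond at C12 is touched.

## Steps

Step 1
Reactants: 1 3-pentanone; 2 propanoic anhydride
Product: 3 2,6-diethyl-3,5-dimethyl-4H-pyran-4-one
Conditions: 2 (2.5 equiv), polyphosphoric acid, 100 °C
Reagents that add atoms: none
Why: Acid-mediated double C-acylation of the ketone at both α-carbons gives the 1,3,5-triketone, which cyclodehydrates in the same medium to the symmetric 4-pyranone; no stereocentre is formed.

Step 2
Reactants: 3 2,6-diethyl-3,5-dimethyl-4H-pyran-4-one; 4 N-methoxy-N-methylpropanamide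
Product: 6 rac-2-ethyl-3,5-dimethyl-6-(3-oxopentan-2-yl)-4H-pyran-4-one, via lithiated pyranone 5 (not isolated)
Conditions: LiN(i-Pr)2 (LDA, 1.05 equiv), THF, −78 °C; then 4, −78 → −40 °C; AcOH
Reagents that add atoms: none
Why: Lateral (vinylogous) deprotonation of one ethyl group and acylation with a Weinreb amide; the tetrahedral chelate survives until the quench, so the more acidic product cannot protonate unreacted carbanion. The new centre (C20) is racemic and labile by design.

Step 3
Reactants: 6 rac-2-ethyl-3,5-dimethyl-6-(3-oxopentan-2-yl)-4H-pyran-4-one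
Product: 7 2-ethyl-6-[(2R,3R)-3-hydroxypentan-2-yl]-3,5-dimethyl-4H-pyran-4-one
Conditions: anti-Prelog NADPH-dependent ketoreductase (panel hit of the Lactobacillus kefir alcohol dehydrogenase type), NADP+ (cat.), i-PrOH (10% v/v), triethanolamine buffer pH 8.5, MgSO4 (2 mM), DMSO (5%), 30 °C
Reagents that add atoms: none
Why: Ketoreductase-catalysed dynamic reductive kinetic resolution, as established for 2-substituted β-keto esters. C20 lies between the ketone and C19 of ring B and racemises in the buffer; the enzyme accepts only the ketone enantiomer that leads to 7 and delivers hydride to the face that gives (21R). The vinylogous-ester carbonyl of the ring is not a substrate.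

Step 4
Reactants: 8 prop-2-yn-1-ol
Product: 10 (E)-3-bromo-2-methylprop-2-en-1-ol, via alkenylalane 9 (not isolated)
Conditions: AlMe3 (3 equiv), Cp2ZrCl2 (0.25 equiv), CH2Cl2, 0 °C → rt; then N-bromosuccinimide, THF, −30 → 0 °C; aq. HCl
Reagents that add atoms: trimethylaluminium, C[Al](C)C; N-bromosuccinimide, O=C1CCC(=O)N1Br
Why: Zirconium-catalysed Negishi methylalumination adds CH3 and Al syn across the alkyne with methyl on the internal carbon; brominolysis of the C–Al bond with retention fixes the E geometry of the future C9=C10 alkene.

Step 5
Reactants: 10 (E)-3-bromo-2-methylprop-2-en-1-ol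
Product: 11 (E)-3-bromo-2-methylprop-2-enal
Conditions: activated MnO2 (10 equiv), CH2Cl2, rt; filtered, concentrated cold
Reagents that add atoms: none
Why: Selective allylic oxidation with MnO2; the alkene geometry and the C–Br bond are unaffected.

Step 6
Reactants: 11 (E)-3-bromo-2-methylprop-2-enal; 12 (4S)-4-benzyl-3-propanoyl-1,3-oxazolidin-2-one
Product: 14 (4S)-4-benzyl-3-[(2R,3S,4E)-5-bromo-3-hydroxy-2,4-dimethylpent-4-enoyl]-1,3-oxazolidin-2-one, via trimethylsilyl ether 13 (not isolated)
Conditions: MgCl2 (0.2 equiv), Et3N (2 equiv), Me3SiCl (1.5 equiv), EtOAc, rt; then CF3CO2H (cat.), MeOH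
Reagents that add atoms: none
Why: Evans magnesium-halide-catalysed direct anti-aldol: soft enolisation gives the chelated Z-enolate, which adds to the non-enolisable enal through a boat transition state. The auxiliary sets C12 and the anti transition state sets C11; silylation of the aldolate turns the catalyst over and the silyl group is removed on work-up.

Step 7
Reactants: 14 (4S)-4-benzyl-3-[(2R,3S,4E)-5-bromo-3-hydroxy-2,4-dimethylpent-4-enoyl]-1,3-oxazolidin-2-one
Product: 15 (2R,3S,4E)-5-bromo-3-hydroxy-N-methoxy-N,2,4-trimethylpent-4-enamide
Conditions: MeONHMe·HCl (3 equiv), AlMe3 (3 equiv), CH2Cl2, −20 → 0 °C; aq. HCl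
Reagents that add atoms: N,O-dimethylhydroxylamine hydrochloride, CNOC.Cl
Why: Weinreb transamidation of the imide, assisted by the free β-hydroxyl as its aluminium alkoxide, so attack is at the exocyclic carbonyl; C12 is not epimerised and the auxiliary is recovered.

Step 8
Reactants: 3 2,6-diethyl-3,5-dimethyl-4H-pyran-4-one
Product: 16 rac-2-(1-chloroethyl)-6-ethyl-3,5-dimethyl-4H-pyran-4-one
Conditions: N-chlorosuccinimide (0.5 equiv based on 3), dibenzoyl peroxide (5 mol%), PhH, 80 °C; unreacted 3 recovered by chromatography
Reagents that add atoms: N-chlorosuccinimide, O=C1CCC(=O)N1Cl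
Why: Free-radical chain chlorination of the Wohl–Ziegler type at a lateral CH2, as known for 2-alkyl-4-pyranones and benzylic positions. Hydrogen abstraction there gives a secondary radical conjugated through the ring C=C to the ring carbonyl, more stabilised than the primary radical from a ring methyl, whose conjugation with the carbonyl is only crossed. The excess of 3 holds back a second chlorination, and the racemic chloride is what the stereoconvergent step 11 needs.

Step 9
Reactants: 7 2-ethyl-6-[(2R,3R)-3-hydroxypentan-2-yl]-3,5-dimethyl-4H-pyran-4-one; 15 (2R,3S,4E)-5-bromo-3-hydroxy-N-methoxy-N,2,4-trimethylpent-4-enamide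
Product: 19 2-[(4R,5S,6E)-7-bromo-5-hydroxy-4,6-dimethyl-3-oxohept-6-en-2-yl]-6-[(2R,3R)-3-hydroxypentan-2-yl]-3,5-dimethyl-4H-pyran-4-one (both epimers at C14), via dilithiated hydroxy pyranone 17 (not isolated), via lithium alkoxide of the amide 18 (not isolated)
Conditions: 7, LiN(i-Pr)2 (2.1 equiv), THF, −78 °C; 15 pre-treated with LiN(i-Pr)2 (1.0 equiv), THF, −78 °C, added by cannula; −78 → −40 °C; AcOH, −78 °C
Reagents that add atoms: none
Why: Lateral acylation with a Weinreb amide forms C13–C14; the C21 alkoxide disfavours deprotonation at the adjacent C20, so the second equivalent of base takes the C14 CH2. The C11 alkoxide and the tetrahedral chelate protect C12 from enolisation. C14 is formed unselectively, which is intended.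

Step 10
Reactants: 19 2-[(4R,5S,6E)-7-bromo-5-hydroxy-4,6-dimethyl-3-oxohept-6-en-2-yl]-6-[(2R,3R)-3-hydroxypentan-2-yl]-3,5-dimethyl-4H-pyran-4-one (both epimers at C14)
Product: 20 2-[(2S,3S,4S,5S,6E)-7-bromo-3,5-dihydroxy-4,6-dimethylhept-6-en-2-yl]-6-[(2R,3R)-3-hydroxypentan-2-yl]-3,5-dimethyl-4H-pyran-4-one
Conditions: Me4NBH(OAc)3 (6 equiv), MeCN/AcOH (1:1), −30 → 0 °C
Reagents that add atoms: none
Why: Proposed new method: an Evans–Saksena hydroxyl-directed reduction run as a dynamic kinetic resolution; the C11 hydroxyl exchanges onto boron and the alkoxydiacetoxyborohydride delivers hydride intramolecularly to the acid-activated C13 carbonyl through a six-membered chair transition state (C10 side chain and C12 methyl equatorial), which fixes C13 anti to the C11 oxygen (13S) whatever the configuration of C14. C14 is α to this ketone and also the lateral carbon on C15 of ring B, so in acetic acid (hydrogen-bonded or protonated pyranone carbonyl) it should enolise through the cross-conjugated dienol much faster than C12 (a plain ketone α-carbon) or C20 (a plain lateral carbon), and the two C14 epimers of 19 interconvert during the reduction. The epimer that leads to 20 should be reduced faster because on the face dictated by C11 it can adopt the Felkin–Anh arrangement (ring B anti to the incoming hydride, C14–H towards C12, C14–CH3 towards the carbonyl oxygen), which gives the 13,14-anti relationship of the target. The closest known reaction types are the Evans–Saksena 1,3-anti reduction of β-hydroxy ketones and the dynamic kinetic resolution of α-aryl ketones in transfer hydrogenation. The step closes no ring. It needs epimerisation at C14 faster than hydride transfer (secured by the double activation of C14–H, with the temperature raised towards 0 °C if reduction outpaces equilibration), discrimination between the C14 epimers (secured by the size and acceptor character of ring B with its flanking C16 methyl), and chemoselectivity (triacetoxyborohydride reduces only the ketone to which it is tethered, so the ring carbonyl and the alkenyl bromide are left alone).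

Step 11
Reactants: 20 2-[(2S,3S,4S,5S,6E)-7-bromo-3,5-dihydroxy-4,6-dimethylhept-6-en-2-yl]-6-[(2R,3R)-3-hydroxypentan-2-yl]-3,5-dimethyl-4H-pyran-4-one; 16 rac-2-(1-chloroethyl)-6-ethyl-3,5-dimethyl-4H-pyran-4-one
Product: 21 2-ethyl-6-[(2S,3E,5S,6S,7S,8S)-5,7-dihydroxy-8-{6-[(2R,3R)-3-hydroxypentan-2-yl]-3,5-dimethyl-4-oxo-4H-pyran-2-yl}-4,6-dimethylnon-3-en-2-yl]-3,5-dimethyl-4H-pyran-4-one
Conditions: 16 (2 equiv), NiCl2(dme) (10 mol%), cyclopropane-1,1-diyl-bridged bis(indano-oxazoline) ligand (11 mol%, the enantiomer that gives the S arrangement in the parent 1-arylethyl series), manganese powder (3 equiv), NaI (0.5 equiv), N,N-dimethylacetamide, 0 °C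
Reagents that add atoms: none
Why: Nickel-catalysed enantioconvergent reductive cross-electrophile coupling of a secondary benzylic-type chloride with an alkenyl bromide. Zerovalent nickel inserts into C9–Br with retention of the E geometry; halogen abstraction from either enantiomer of 16 gives the same planar, pyranone-stabilised C8 radical, and its capture and reductive elimination at the chiral nickel centre set C8 (S) under catalyst control. No base is present, so the methines at C8, C14 and C20 and the three free hydroxyls are not touched.

## Compound list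

1 | 3-pentanone | CCC(=O)CC | starting material
2 | propanoic anhydride | CCC(=O)OC(=O)CC | starting material
3 | 2,6-diethyl-3,5-dimethyl-4H-pyran-4-one | CCc1oc(CC)c(C)c(=O)c1C | intermediate
4 | N-methoxy-N-methylpropanamide | CCC(=O)N(C)OC | starting material
5 | [1-(6-ethyl-3,5-dimethyl-4-oxo-4H-pyran-2-yl)ethyl]lithium (lateral anion of 3, drawn as the C-lithio form) | CCc1oc(C(C)[Li])c(C)c(=O)c1C | intermediate (not isolated)
6 | rac-2-ethyl-3,5-dimethyl-6-(3-oxopentan-2-yl)-4H-pyran-4-one | CCC(=O)C(C)c1oc(CC)c(C)c(=O)c1C | intermediate
7 | 2-ethyl-6-[(2R,3R)-3-hydroxypentan-2-yl]-3,5-dimethyl-4H-pyran-4-one | CCc1oc([C@H](C)[C@H](O)CC)c(C)c(=O)c1C | intermediate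
8 | prop-2-yn-1-ol | C#CCO | starting material
9 | (E)-[3-(dimethylalumanyloxy)-2-methylprop-1-en-1-yl]dimethylalumane | C[Al](C)/C=C(\C)CO[Al](C)C | intermediate (not isolated)
10 | (E)-3-bromo-2-methylprop-2-en-1-ol | Br/C=C(\C)CO | intermediate
11 | (E)-3-bromo-2-methylprop-2-enal | Br/C=C(\C)C=O | intermediate
12 | (4S)-4-benzyl-3-propanoyl-1,3-oxazolidin-2-one | CCC(=O)N1[C@@H](Cc2ccccc2)COC1=O | starting material
13 | (4S)-4-benzyl-3-[(2R,3S,4E)-5-bromo-2,4-dimethyl-3-(trimethylsilyloxy)pent-4-enoyl]-1,3-oxazolidin-2-one | Br/C=C(\C)[C@@H](O[Si](C)(C)C)[C@@H](C)C(=O)N1[C@@H](Cc2ccccc2)COC1=O | intermediate (not isolated)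
14 | (4S)-4-benzyl-3-[(2R,3S,4E)-5-bromo-3-hydroxy-2,4-dimethylpent-4-enoyl]-1,3-oxazolidin-2-one | Br/C=C(\C)[C@@H](O)[C@@H](C)C(=O)N1[C@@H](Cc2ccccc2)COC1=O | intermediate
15 | (2R,3S,4E)-5-bromo-3-hydroxy-N-methoxy-N,2,4-trimethylpent-4-enamide | Br/C=C(\C)[C@@H](O)[C@@H](C)C(=O)N(C)OC | intermediate
16 | rac-2-(1-chloroethyl)-6-ethyl-3,5-dimethyl-4H-pyran-4-one | CCc1oc(C(C)Cl)c(C)c(=O)c1C | intermediate
17 | dilithio derivative of 7 (C21 alkoxide, C14 lateral carbanion) | [Li]C(C)c1oc([C@H](C)[C@H](O[Li])CC)c(C)c(=O)c1C | intermediate (not isolated)
18 | lithium alkoxide of 15 | Br/C=C(\C)[C@@H](O[Li])[C@@H](C)C(=O)N(C)OC | intermediate (not isolated)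
19 | 2-[(4R,5S,6E)-7-bromo-5-hydroxy-4,6-dimethyl-3-oxohept-6-en-2-yl]-6-[(2R,3R)-3-hydroxypentan-2-yl]-3,5-dimethyl-4H-pyran-4-one (both epimers at C14) | Br/C=C(\C)[C@@H](O)[C@@H](C)C(=O)C(C)c1oc([C@H](C)[C@H](O)CC)c(C)c(=O)c1C | intermediate
20 | 2-[(2S,3S,4S,5S,6E)-7-bromo-3,5-dihydroxy-4,6-dimethylhept-6-en-2-yl]-6-[(2R,3R)-3-hydroxypentan-2-yl]-3,5-dimethyl-4H-pyran-4-one | Br/C=C(\C)[C@@H](O)[C@@H](C)[C@H](O)[C@H](C)c1oc([C@H](C)[C@H](O)CC)c(C)c(=O)c1C | intermediate
21 | 2-ethyl-6-[(2S,3E,5S,6S,7S,8S)-5,7-dihydroxy-8-{6-[(2R,3R)-3-hydroxypentan-2-yl]-3,5-dimethyl-4-oxo-4H-pyran-2-yl}-4,6-dimethylnon-3-en-2-yl]-3,5-dimethyl-4H-pyran-4-one | CCc1oc([C@@H](C)/C=C(\C)[C@@H](O)[C@@H](C)[C@H](O)[C@H](C)c2oc([C@H](C)[C@H](O)CC)c(C)c(=O)c2C)c(C)c(=O)c1C | target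

## Step count and risks

Total steps: 11. Longest linear sequence: 7 steps (8 → 10 → 11 → 14 → 15 → 19 → 20 → 21; steps 4, 5, 6, 7, 9, 10, 11). The ring B branch (steps 1, 2, 3) and the chloride (step 8) join at steps 9 and 11.

**Step 10 (key step, bears the label).**
- What may go wrong: epimerisation at C14 may be slower than hydride delivery, or the two C14 epimers may be reduced at similar rates, so that C13 is set but C14 is not. Prolonged exposure to acetic acid may ionise the allylic C11 hydroxyl.
- Fallback (known chemistry), from 15 and 7, returning at 20: amide 15 is silylated (Et3SiOTf, 2,6-lutidine) to the triethylsilyl ether F1 and reduced with i-Bu2AlH to the aldehyde F2. The dianion 17, made from 7 as in step 9, is added to F2 at −78 °C in a lateral aldol reaction. Felkin and 1,3-anti induction reinforce each other in this anti-configured aldehyde and set C13; C14 is formed with only simple diastereoselection, so the wanted adduct F3 is separated by chromatography from its C14 epimer F4. HF·pyridine then removes the silyl group of F3 to give 20.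

**Step 11.**
- What may go wrong: slow oxidative addition to the hindered trisubstituted alkenyl bromide may let homocoupling or reduction of the chloride dominate. A mismatch between the ligand and the six stereocentres of 20 may erode facial control at C8. The free hydroxyls may bind nickel.
- Fallback, from 16 and 20, returning at 21: chloride 16 is converted with zinc dust and LiCl into the lateral zinc reagent F5, which is coupled with 20 in a Negishi reaction (Pd(OAc)2, SPhos, THF, rt; excess F5 to allow for the hydroxyls). This gives 21 together with its C8 epimer F6 without stereocontrol; the two diastereomers are separated by preparative HPLC.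

**Step 3.**
- What may go wrong: no panel enzyme may accept an ethyl ketone with a branched second substituent in the anti-Prelog sense, or racemisation of C20 in the buffer may be slower than reduction so that the resolution stops being dynamic.
- Fallback, from 6, returning at 7: Felkin-controlled reduction of 6 (NaBH4, CeCl3·7H2O, MeOH, −78 °C) gives the racemic anti alcohol, that is 7 together with its enantiomer F7. Lipase-catalysed acylation (Candida antarctica lipase B, vinyl acetate) takes the (R)-carbinol to the acetate F8, which is separated from F7 and hydrolysed with the same lipase in buffer to 7.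

**Step 9.**
- What may go wrong: proton transfer from C12–H or C20–H to the lateral carbanion may outrun addition to the hindered, alkoxide-bearing amide, and the C21 alkoxide may undergo retro-aldol cleavage on warming.
- Fallback, from 7 and the aldehyde F2 (made from 15 as in the fallback to step 10), returning at 19: alcohol 7 is silylated to the triethylsilyl ether F9. Its lateral monoanion (LiN(i-Pr)2, THF, −78 °C) is added to F2 to give the aldol adduct F10 as a mixture at C13 and C14. Dess–Martin oxidation of the C13 carbinol gives the ketone F11, and HF·pyridine removes both silyl groups to give 19. The configurations at C13 and C14 are irrelevant at this point, since step 10 sets both.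

**Step 8.**
- What may go wrong: hydrogen abstraction by the chain-carrying radical may be poorly selective between the lateral CH2, the ring methyls and the terminal CH3 of the ethyl groups, and a second chlorination may compete with the first.
- Fallback, from 3, returning at 16: 3 is deprotonated at one lateral CH2 with NaN(SiMe3)2 in THF at −78 °C to the sodium derivative F12, and this solution is added to hexachloroethane in THF at −78 °C. Electrophilic chlorination of the carbanion gives 16 with the site fixed by the deprotonation; the inverse addition keeps the more acidic product away from unreacted carbanion.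

## Further compounds

F1 | step 10 | (2R,3S,4E)-5-bromo-N-methoxy-N,2,4-trimethyl-3-(triethylsilyloxy)pent-4-enamide | Br/C=C(\C)[C@@H](O[Si](CC)(CC)CC)[C@@H](C)C(=O)N(C)OC
F2 | step 10 | (2R,3S,4E)-5-bromo-2,4-dimethyl-3-(triethylsilyloxy)pent-4-enal | Br/C=C(\C)[C@@H](O[Si](CC)(CC)CC)[C@@H](C)C=O
F3 | step 10 | 2-[(2S,3S,4S,5S,6E)-7-bromo-3-hydroxy-4,6-dimethyl-5-(triethylsilyloxy)hept-6-en-2-yl]-6-[(2R,3R)-3-hydroxypentan-2-yl]-3,5-dimethyl-4H-pyran-4-one | Br/C=C(\C)[C@@H](O[Si](CC)(CC)CC)[C@@H](C)[C@H](O)[C@H](C)c1oc([C@H](C)[C@H](O)CC)c(C)c(=O)c1C
F4 | step 10 | 2-[(2R,3S,4S,5S,6E)-7-bromo-3-hydroxy-4,6-dimethyl-5-(triethylsilyloxy)hept-6-en-2-yl]-6-[(2R,3R)-3-hydroxypentan-2-yl]-3,5-dimethyl-4H-pyran-4-one | Br/C=C(\C)[C@@H](O[Si](CC)(CC)CC)[C@@H](C)[C@H](O)[C@@H](C)c1oc([C@H](C)[C@H](O)CC)c(C)c(=O)c1C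
F5 | step 11 | [1-(6-ethyl-3,5-dimethyl-4-oxo-4H-pyran-2-yl)ethyl]zinc chloride | CCc1oc(C(C)[Zn]Cl)c(C)c(=O)c1C
F6 | step 11 | 2-ethyl-6-[(2R,3E,5S,6S,7S,8S)-5,7-dihydroxy-8-{6-[(2R,3R)-3-hydroxypentan-2-yl]-3,5-dimethyl-4-oxo-4H-pyran-2-yl}-4,6-dimethylnon-3-en-2-yl]-3,5-dimethyl-4H-pyran-4-one | CCc1oc([C@H](C)/C=C(\C)[C@@H](O)[C@@H](C)[C@H](O)[C@H](C)c2oc([C@H](C)[C@H](O)CC)c(C)c(=O)c2C)c(C)c(=O)c1C
F7 | step 3 | 2-ethyl-6-[(2S,3S)-3-hydroxypentan-2-yl]-3,5-dimethyl-4H-pyran-4-one | CCc1oc([C@@H](C)[C@@H](O)CC)c(C)c(=O)c1C
F8 | step 3 | (2R,3R)-2-(6-ethyl-3,5-dimethyl-4-oxo-4H-pyran-2-yl)pentan-3-yl acetate | CCc1oc([C@H](C)[C@H](OC(C)=O)CC)c(C)c(=O)c1C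
F9 | step 9 | 2-ethyl-3,5-dimethyl-6-[(2R,3R)-3-(triethylsilyloxy)pentan-2-yl]-4H-pyran-4-one | CCc1oc([C@H](C)[C@H](O[Si](CC)(CC)CC)CC)c(C)c(=O)c1C
F10 | step 9 | 2-[(4S,5S,6E)-7-bromo-3-hydroxy-4,6-dimethyl-5-(triethylsilyloxy)hept-6-en-2-yl]-3,5-dimethyl-6-[(2R,3R)-3-(triethylsilyloxy)pentan-2-yl]-4H-pyran-4-one (mixture at C13 and C14) | Br/C=C(\C)[C@@H](O[Si](CC)(CC)CC)[C@@H](C)C(O)C(C)c1oc([C@H](C)[C@H](O[Si](CC)(CC)CC)CC)c(C)c(=O)c1C
F11 | step 9 | 2-[(4R,5S,6E)-7-bromo-4,6-dimethyl-3-oxo-5-(triethylsilyloxy)hept-6-en-2-yl]-3,5-dimethyl-6-[(2R,3R)-3-(triethylsilyloxy)pentan-2-yl]-4H-pyran-4-one (both epimers at C14) | Br/C=C(\C)[C@@H](O[Si](CC)(CC)CC)[C@@H](C)C(=O)C(C)c1oc([C@H](C)[C@H](O[Si](CC)(CC)CC)CC)c(C)c(=O)c1C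
F12 | step 8 | [1-(6-ethyl-3,5-dimethyl-4-oxo-4H-pyran-2-yl)ethyl]sodium | CCc1oc(C(C)[Na])c(C)c(=O)c1C
A1 | alternative 1 | (2S,8R,9R)-1-[(4-methoxyphenyl)methoxy]-2,4,6,8-tetramethyl-9-(triethylsilyloxy)undecane-3,5,7-trione | COc1ccc(COC[C@H](C)C(=O)C(C)C(=O)C(C)C(=O)[C@H](C)[C@H](O[Si](CC)(CC)CC)CC)cc1
A2 | alternative 2 | (2R,3S,4E,6S)-6-(6-ethyl-3,5-dimethyl-4-oxo-4H-pyran-2-yl)-2,4-dimethyl-3-(triethylsilyloxy)hept-4-enal | CCc1oc([C@@H](C)/C=C(\C)[C@@H](O[Si](CC)(CC)CC)[C@@H](C)C=O)c(C)c(=O)c1C
A3 | alternative 3 | 3,5-dimethyl-2-(3-oxopentan-2-yl)-6-[(2R,3R)-3-(triethylsilyloxy)pentan-2-yl]-4H-pyran-4-one | CCC(=O)C(C)c1oc([C@H](C)[C@H](O[Si](CC)(CC)CC)CC)c(C)c(=O)c1C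
A4 | alternative 3 | (2E,4S)-4-(6-ethyl-3,5-dimethyl-4-oxo-4H-pyran-2-yl)-2-methylpent-2-enal | CCc1oc([C@@H](C)/C=C(\C)C=O)c(C)c(=O)c1C
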